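(The data are simulated on assumed constants; noise was put on by code.)

Colleague, you wanted a quick number for the flask, and your hunch was that more E simply means more D. Both earlier runs back you, but read their tails before their peaks.

all flasks: Q 0.30 M
- cedar: E 0.14 M; run made earlier
- oak: E 0.20 M; run made earlier
- flask: E 0.270 M; time 20 h

| run | time / h | D / % | Q / % |
|---|---|---|---|
| cedar | 0.333 | 3.1 | 31.0 |
| cedar | 0.667 | 7.4 | 10.2 |
| cedar | 1.33 | 16.3 | 1.5 |
| cedar | 3.00 | 8.5 | 0 |
| cedar | 6.00 | 7.9 | 0 |
| cedar | 12.0 | 9.1 | 0 |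
| oak | 0.333 | 3.6 | 32.0 |
| oak | 0.667 | 11.1 | 7.1 |
| oak | 1.33 | 20.6 | 0 |
| oak | 3.00 | 13.0 | 1.2 |
| oak | 6.00 | 10.8 | 0 |
| oak | 12.0 | 11.9 | 1.5 |

(readings scatter by 1 percentage point)

- when, up to 20 h, the flask holds most D
- the amount of D, in percent of the Q charged, at that time

- the numbers in the tables scatter by 1 percentage point (one standard deviation)

Count E as a fraction of the Q charged: 0.467 in cedar, 0.667 in oak, 0.900 in the flask. The last three readings of D average 8.50% in cedar and 11.9% in oak, so dividing each by its E fraction gives 18.2% and 17.8%. Their mean is 18.0%: call this the plateau share, the D left on the tail as a fraction of the E charged. My own reckoning from it puts the flask's tail near 16.2%. In cedar and oak the highest reading of D stands above the tail, and my forecast for the flask's peak is 27% at 1.5 h, on the grounds that “Everything about D scales with E charged”.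

The flask gives 23.2% at 1.42 h, inside the margin and 3.8 percentage points under the forecast, and it holds 16.1% at 20.0 h.

    Q → J (k = 0.0590 min⁻¹)
    E + J ⇌ G (K = 80.0 M⁻¹, k = 0.0560 M⁻¹ min⁻¹)
    J → L (k = 0.0360 min⁻¹)
    G ⇌ Z (K = 0.480, k = 0.0160 min⁻¹)
    E + L → D (k = 0.160 M⁻¹ min⁻¹)
    D ⇌ X (K = 3.80, k = 0.0200 min⁻¹)

The largest single pull on the flask's peak is the path from D to X: without it the flask's highest D is 76.3% instead of 23.2%. The flask's 16.1% of D at 20.0 h, on 0.900 of E, is a plateau share of 17.9%. A further flask with E cut to 0.11 M has the share pointing to 6.61%, and it holds 6.63% of D at 20.0 h.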